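## Structural features

The target is a cyclopent-2-en-1-one in which every ring carbon is substituted: C1 is the ketone, C2 carries a (Z)-pent-2-enyl chain, C3 a seven-methylene chain ending in a methyl ester, C4 a secondary hydroxyl and C5 a bromine. The two chains meet the ring at the tetrasubstituted C2=C3 double bond. The only stereocentres, C4 (R) and C5 (S), are adjacent, with oxygen and bromine trans. Fragile elements are the β-hydroxy-α-bromo ketone (a C5 enolate would expel the C4 oxygen), the skipped Z-alkene (its C1' methylene becomes doubly allylic once C2 is sp2), the reducible C–Br bond and the methyl ester. The real difficulty is the order of events: C4 must be set in absolute terms, one halogen must end up at C5 trans to it without enolisation toward C5 while the C4 oxygen is in place, and C2=C3 must be introduced without drawing the side-chain alkene into conjugation. The key step exploits the fact that C1(=O), C5 with its halogen, C4 with its oxygen and C3 with its chain are exactly the atoms of a 2,2-dihalo-3-alkoxycyclobutanone (the adduct of a dihaloketene and a Z-enol ether); only C2 with its pentenyl chain is missing, and a one-carbon ring enlargement can insert it between C1 and C3.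

## Logic of the disconnections

26 from 25. The last bond cut is the ether bond between the C4 oxygen and the benzylic carbon of the auxiliary. The auxiliary thereby serves as the only hydroxyl protection of the route, and the C4–O bond is never broken after it is formed. The forward step must ionise the benzylic C–O bond under acid alone, because 26 does not tolerate base.

25 from 24. The C5–Br bond is cut and re-formed with inversion. Hydrogen delivery to a C5 radical next to the very large C4 ether is expected on the open face, which leaves bromine cis; separating halogen count from halogen configuration makes each problem simple. The forward step needs a substitution at C5 that never passes through a C5 enolate.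

24 from 23. One of the two C5–Br bonds is restored. Holding C5 as CBr2 up to this point removes every C5 hydrogen and so protects the C4 oxygen from β-elimination in all earlier steps. The forward step must stop after one bromine and leave the skipped alkene alone.

23 from 19 by way of 21. The C2=C3 π bond is exchanged for a C2–H and a C3–H bond, with 21 carrying a leaving group on C2. The cut is needed because a ring enlargement can only deliver sp3 carbons at C2 and C3. It reduces the tetrasubstituted enone to a ketone with a single enolisable position. The forward sequence demands a syn elimination into the ring and not into the side chain.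

19 from 13 and 18. The C1–C2 and C2–C3 bonds are cut, which removes C2 with its whole side chain and contracts the ring to four members. What remains in 13 is an array that one cycloaddition can assemble, and the union is convergent. The forward step requires migration of C3 and not of C5, and a single homologation.

18 from 14 by way of 17, 16 and 15. The C=N bond of 18 is traced back to the C–O bond of 14; the diazo carbon is the carbinol carbon. A sulfonamide nitrogen is introduced, freed and nitrosated, so that 18 is released by base only when needed. This avoids low-molecular-weight azides and nitrosoureas. The demands are retention of the Z-alkene and no isolation of 18.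

13 from 10 and 12, the latter from 11. The four-membered ring is cut at the C4–C5 bond and at the bond between the carbonyl carbon and C3. A ketene–alkene cycloaddition makes both bonds, turns the Z geometry of 10 into the cis relationship of C3 and C4, and lets the auxiliary on oxygen choose the face. The forward step must be face-selective and must not cleave the acid-sensitive enol ether.

10 from 9. The C3=C4 alkene is taken back to an alkyne. The triple bond allows the chain to be attached by alkylation, and syn delivery of hydrogen then gives only the Z isomer. The reduction must stop at the alkene.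

9 from 4 and 5. The bond between the future C3 and the first methylene of the ester chain is cut, together with the O–CH3 bond of the ester. An acetylide alkylation makes the former; the carboxyl group travels as its lithium salt, which an acetylide does not attack, and is methylated in the same flask. This uses the commercial bromo acid with no separate masking and unmasking. No free acid may ever meet the ynol ether.

4 from 1 and 2. The O–C(sp2) bond is cut. Compound 2 supplies the two carbons that become C3 and C4, and 1 supplies the oxygen that ends as the C4 hydroxyl. The forward step is a vinylic substitution by the alkoxide of 1 that does not touch its stereocentre.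

## Other disconnections considered

Alternative 1: Piancatelli rearrangement.
- Cut: the C4–C5 ring bond and the C4–O bond, leading back to the furylmethanol A2, whose furan C3 and C4 carry the two chains.
- Forward key step: aqueous acid ionises the carbinol, water adds at the free furan α-position, the ring opens to a pentadienyl cation and a conrotatory 4π closure gives the 4-hydroxycyclopentenone A1.
- In favour: enone, both chains and the C4 oxygen appear in one operation from an achiral aromatic precursor. No diazo compound and no chalcogen are needed, which is better than the chosen plan on safety. The C2=C3 bond is inherited from the furan, so no dehydrogenation and no exo/endo question arise, which is also better.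
- Against: the carbinol carbon of A2 is primary, so the initiating cation lacks a stabilising substituent and furan polymerisation should compete. A furan with two different alkyl groups at C3 and C4 is itself a multi-step target. The closure has no control element for C4, so A1 would be racemic and would need a resolution or an asymmetric variant not established for water as nucleophile. C5 arrives as CH2, so bromine must be introduced later by enolisation toward C5, next to the β-oxygen, where elimination threatens.
- Comparison: on structure the chosen plan delivers C4 in absolute form and C5 already halogenated, which A1 lacks. On mechanism a cationic electrocyclisation is set against a strain-driven 1,2-shift whose regiochemistry the substrate fixes. On step count to the ring the alternative is the equal or the better, but resolution, hydroxyl protection and late bromination would use up that lead.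

Alternative 2: Nozaki–Hiyama–Kishi closure.
- Cut: the C1–C2 bond, leading to the iodo-aldehyde A4.
- Forward key step: CrCl2 with catalytic NiCl2 converts the C–I bond into a carbon–chromium bond (zerovalent nickel inserts first), and this adds to the aldehyde in a 5-exo-trig sense to give the cyclopentenol A3. Oxidation of A3 gives the silyl ether A5, and desilylation gives A1.
- In favour: high chemoselectivity (ester, silyl ether and skipped alkene are tolerated) and neutral ring formation. The C2=C3 bond is fixed by the alkene geometry of A4, which is better than the chosen plan's dehydrogenation. C4 could be set by a catalytic asymmetric step before cyclisation, which is equal in outcome.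
- Against: A4 is a stereodefined tetrasubstituted iodoalkene with three different carbon chains, so the difficulty is moved, not removed. Its β-silyloxy aldehyde is prone to elimination. Stoichiometric divalent chromium is toxic waste and would also reduce an α-bromo ketone, so bromine again has to come last. An extra oxidation is needed.
- Comparison: on structure it is equal on convergence and better on alkene placement, but worse on C5. On mechanism an organometallic carbonyl addition replaces a rearrangement. On step economy the synthesis of A4 plus oxidation, desilylation and bromination should make it longer.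

Alternative 3: enantioselective rhodium hydroacylation.
- Cut: the C1–C5 bond, leading to the silyloxy dienal A6.
- Forward key step: a cationic monovalent rhodium complex of a chiral bisphosphine inserts into the formyl C–H bond, hydride passes to the silyloxy-bearing alkene carbon C4, and C–C reductive elimination closes A5 with C4 set by the ligand.
- In favour: catalytic asymmetric induction in place of a stoichiometric auxiliary, which is better than the chosen plan. Full atom economy, and the enone oxidation level is reached directly, which is also better.
- Against: the usual substrates are 4-alkenals with simple alkenes. Here the alkene is a 1,1-disubstituted silyl enol ether inside a hydrolytically labile 2-silyloxydiene, and the aldehyde is a hindered tetrasubstituted enal. Decarbonylation and chelation or isomerisation of the skipped Z-alkene could compete. A6 must be made as one alkene isomer from an ene-dicarbonyl that tends to cyclise to a furan. Bromination at C5 still comes last.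
- Comparison: on structure it sets C4 as well as the chosen plan but leaves C5 open. On mechanism a catalyst-controlled C–H activation on an untested alkene class is set against a substrate-controlled rearrangement of a well-behaved class. On step count after ring closure it is the equal or the better, but the overall length depends on A6.

Key step: step 8

Assumption: dibromoketene is taken to add to the Z-enol ether of the (R)-auxiliary on the face that gives the (1S,2R)-cyclobutanone 13; if the intrinsic preference is the opposite, the commercially available (S)-alcohol is used in step 1 and no later step changes.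

## Route

Step 1
Reactants: 1 (R)-1-(2,4,6-triisopropylphenyl)ethanol; 2 trichloroethylene
Product: 4 (R)-1-(2,4,6-triisopropylphenyl)ethyl (E)-1,2-dichlorovinyl ether, via dichloroacetylene 3 (not isolated)
Conditions: KH, THF, 0 °C to rt; then 2, −50 °C to rt
Reagents that add atoms: none
Why: Base-induced dehydrochlorination of 2 gives 3 only transiently and in dilute cold solution, and the potassium alkoxide of 1 adds to it in an anti sense; the net vinylic substitution (addition–elimination) leaves the carbinol stereocentre untouched.

Step 2
Reactants: 4 (R)-1-(2,4,6-triisopropylphenyl)ethyl (E)-1,2-dichlorovinyl ether; 5 8-bromooctanoic acid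
Product: 9 methyl 10-[(1R)-1-(2,4,6-triisopropylphenyl)ethoxy]dec-9-ynoate, via lithium alkoxyacetylide 6 (not isolated), via lithium 8-bromooctanoate 7 (not isolated), via lithium ynoate salt 8 (not isolated)
Conditions: 4, n-BuLi (2.2 equiv), THF, −78 to −40 °C; 7 (from 5, LiN(SiMe3)2, THF, −78 to 0 °C), DMPU, −40 °C to rt; then MeI, rt
Reagents that add atoms: iodomethane, CI
Why: n-BuLi converts 4 into acetylide 6 (deprotonation, loss of LiCl, Cl/Li exchange), which undergoes SN2 alkylation at the primary bromide; the lithium carboxylate is inert to the acetylide and so masks the ester, and O-methylation in the same flask means no free acid meets the acid-sensitive ynol ether.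

Step 3
Reactants: 9 methyl 10-[(1R)-1-(2,4,6-triisopropylphenyl)ethoxy]dec-9-ynoate
Product: 10 methyl (9Z)-10-[(1R)-1-(2,4,6-triisopropylphenyl)ethoxy]dec-9-enoate
Conditions: H2 (1 atm), Pd/BaSO4, pyridine, rt
Reagents that add atoms: none
Why: Syn semi-hydrogenation of the alkyne on poisoned palladium gives the Z-enol ether; pyridine suppresses over-reduction and isomerisation.

Step 4
Reactants: 10 methyl (9Z)-10-[(1R)-1-(2,4,6-triisopropylphenyl)ethoxy]dec-9-enoate; 11 tribromoacetyl bromide
Product: 13 methyl 8-[(1S,2R)-3,3-dibromo-4-oxo-2-[(1R)-1-(2,4,6-triisopropylphenyl)ethoxy]cyclobutyl]octanoate, via dibromoketene 12 (not isolated)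
Conditions: Zn–Cu couple, Et2O/DME, slow addition of 11, 0 °C to rt
Reagents that add atoms: none
Why: Zinc dehalogenation of 11 gives 12, which undergoes a ketene–alkene (2+2) cycloaddition in which the ketene carbonyl carbon bonds to the nucleophilic β-carbon of the enol ether; addition is suprafacial on the alkene, so the Z geometry becomes the cis relationship of chain and alkoxy group, and the triisopropylphenyl group shields one face of the s-trans enol ether, which sets C4 (and with it C3) in the sense of the assumption.

Step 5
Reactants: 14 (Z)-hex-3-en-1-ol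
Product: 15 tert-butyl N-[(Z)-hex-3-enyl]-N-(4-methylphenyl)sulfonylcarbamate
Conditions: TsNHBoc, PPh3, DIAD, THF, 0 °C to rt
Reagents that add atoms: tert-butyl N-(4-methylphenyl)sulfonylcarbamate, Cc1ccc(cc1)S(=O)(=O)NC(=O)OC(C)(C)C
Why: Mitsunobu reaction: the primary alcohol is activated as its alkoxyphosphonium ion and displaced by the acidic sulfonylcarbamate nitrogen; this gives clean mono-N-alkylation without an azide and does not involve the Z-alkene.

Step 6
Reactants: 15 tert-butyl N-[(Z)-hex-3-enyl]-N-(4-methylphenyl)sulfonylcarbamate
Product: 16 N-[(Z)-hex-3-enyl]-4-methylbenzenesulfonamide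
Conditions: CF3CO2H, CH2Cl2, 0 °C to rt
Reagents that add atoms: none
Why: Acidolysis of the tert-butyl carbamate with loss of isobutene and CO2 frees the N–H needed for nitrosation; the 1,2-disubstituted alkene is inert to brief acid at this temperature.

Step 7
Reactants: 16 N-[(Z)-hex-3-enyl]-4-methylbenzenesulfonamide
Product: 17 N-[(Z)-hex-3-enyl]-4-methyl-N-nitrosobenzenesulfonamide
Conditions: NaNO2, AcOH/Ac2O, 0 to 5 °C, dark
Reagents that add atoms: sodium nitrite, [Na+].[O-]N=O
Why: N-Nitrosation of a secondary sulfonamide by nitrous acid in acetic acid; N-nitroso sulfonamides are the most easily handled class of diazoalkane precursors, and 17 is stored cold and used soon.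

Step 8
Reactants: 13 methyl 8-[(1S,2R)-3,3-dibromo-4-oxo-2-[(1R)-1-(2,4,6-triisopropylphenyl)ethoxy]cyclobutyl]octanoate; 17 N-[(Z)-hex-3-enyl]-4-methyl-N-nitrosobenzenesulfonamide
Product: 19 methyl 8-[(1R,2R,5R)-3,3-dibromo-4-oxo-5-[(Z)-pent-2-enyl]-2-[(1R)-1-(2,4,6-triisopropylphenyl)ethoxy]cyclopentyl]octanoate, via (Z)-1-diazohex-3-ene 18 (not isolated)
Conditions: 17, KOH, Et2O/EtOH/H2O, 0 °C (shielded, smooth glassware); cold Et2O layer of 18 (dried over KOH) added to 13, Et2O/MeOH, −78 to 0 °C; AcOH quench
Reagents that add atoms: none
Why: Base cleaves the N–S bond of 17 and the diazotate collapses to 18, which is extracted cold and used at once without distillation because a homoallylic diazoalkane can add slowly to its own double bond. The nucleophilic diazo carbon adds to the carbonyl of 13, which is activated by ring strain and by the two α-bromines, to give a diazonium betaine. Loss of N2 with a 1,2-shift of C3, which migrates with retention, forms the C1–C2 and C2–C3 bonds; the closest known reaction type is the Tiffeneau–Demjanov-type diazoalkane homologation of α,α-dihalocyclobutanones from haloketene cycloadducts. The five-membered ring therefore arises by enlargement of the four-membered ring (one carbon inserted between C1 and C3) and not by an end-to-end cyclisation, and release of cyclobutanone strain drives it. The selectivity needed is migration of C3 and not of C5; the electron-poor CBr2 carbon is a poor migrating group, so the substrate secures it. A second homologation should be slow because the product is an unstrained and more hindered ketone, and a limited excess of 18 at low temperature guards against it. The one new stereocentre, C2, is set under substrate control, the pentenyl group settling trans to the C3 chain (less crowded betaine, more stable product), but either epimer serves because C2 becomes sp2 in step 10. C3 and C4 are not touched, so the configuration set in step 4 is carried into 19.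

Step 9
Reactants: 19 methyl 8-[(1R,2R,5R)-3,3-dibromo-4-oxo-5-[(Z)-pent-2-enyl]-2-[(1R)-1-(2,4,6-triisopropylphenyl)ethoxy]cyclopentyl]octanoate
Product: 21 methyl 8-[(1S,2R,5R)-3,3-dibromo-4-oxo-5-[(Z)-pent-2-enyl]-5-(phenylselanyl)-2-[(1R)-1-(2,4,6-triisopropylphenyl)ethoxy]cyclopentyl]octanoate, via trimethylsilyl enol ether 20 (not isolated)
Conditions: Me3SiOTf, Et3N, CH2Cl2, 0 °C; pentane, filtration; PhSeCl, CH2Cl2, −78 °C
Reagents that add atoms: benzeneselenenyl chloride, Cl[Se]c1ccccc1
Why: Soft enolisation can only go toward C2 because C5 has no hydrogen, and it avoids a strong base next to the CBr2 group; electrophilic selenenylation of the silyl enol ether is much faster than addition of PhSeCl to the isolated alkene and should occur anti to the C3 chain and C4 ether, which places selenium syn to the C3 hydrogen.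

Step 10
Reactants: 21 methyl 8-[(1S,2R,5R)-3,3-dibromo-4-oxo-5-[(Z)-pent-2-enyl]-5-(phenylselanyl)-2-[(1R)-1-(2,4,6-triisopropylphenyl)ethoxy]cyclopentyl]octanoate
Product: 23 methyl 8-[(5R)-4,4-dibromo-3-oxo-2-[(Z)-pent-2-enyl]-5-[(1R)-1-(2,4,6-triisopropylphenyl)ethoxy]cyclopent-1-enyl]octanoate, via selenoxide 22 (not isolated)
Conditions: 30% H2O2, pyridine, CH2Cl2, 0 °C to rt
Reagents that add atoms: none
Why: Selenoxide syn-elimination: the C3 hydrogen is held syn-periplanar to selenium by the five-membered ring, which should favour the endocyclic enone over loss of a side-chain hydrogen; pyridine buffers the PhSeOH released, the CBr2 group still blocks any enolisation toward C5, and C4 is untouched.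

Step 11
Reactants: 23 methyl 8-[(5R)-4,4-dibromo-3-oxo-2-[(Z)-pent-2-enyl]-5-[(1R)-1-(2,4,6-triisopropylphenyl)ethoxy]cyclopent-1-enyl]octanoate
Product: 24 methyl 8-[(4R,5R)-4-bromo-3-oxo-2-[(Z)-pent-2-enyl]-5-[(1R)-1-(2,4,6-triisopropylphenyl)ethoxy]cyclopent-1-enyl]octanoate
Conditions: (Me3Si)3SiH (1.05 equiv), Et3B (cat.), air, toluene, −20 °C
Reagents that add atoms: none
Why: Radical chain monodehalogenation with a tin-free hydride: the silyl radical abstracts bromine from the weak C–Br bond of the gem-dibromide (faster than from the monobromide), and the planar α-keto radical takes hydrogen on the face away from the bulky C4 ether, which should leave bromine cis; a radical, unlike an enolate, does not expel the β-alkoxy group, and cyclisation onto the side chain would need a bridgehead alkene and is excluded by Bredt's rule.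

Step 12
Reactants: 24 methyl 8-[(4R,5R)-4-bromo-3-oxo-2-[(Z)-pent-2-enyl]-5-[(1R)-1-(2,4,6-triisopropylphenyl)ethoxy]cyclopent-1-enyl]octanoate
Product: 25 methyl 8-[(4S,5R)-4-bromo-3-oxo-2-[(Z)-pent-2-enyl]-5-[(1R)-1-(2,4,6-triisopropylphenyl)ethoxy]cyclopent-1-enyl]octanoate
Conditions: LiBr, acetone, rt
Reagents that add atoms: lithium bromide, [Li+].[Br-]
Why: Finkelstein-type degenerate SN2 exchange at the α-keto carbon inverts C5; attack anti to the C4 ether is unhindered while the reverse is blocked, so the less crowded trans isomer should accumulate, and the neutral medium avoids a C5 enolate and hence β-elimination.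

Step 13
Reactants: 25 methyl 8-[(4S,5R)-4-bromo-3-oxo-2-[(Z)-pent-2-enyl]-5-[(1R)-1-(2,4,6-triisopropylphenyl)ethoxy]cyclopent-1-enyl]octanoate
Product: 26 methyl 8-[(4S,5R)-4-bromo-5-hydroxy-3-oxo-2-[(Z)-pent-2-enyl]cyclopent-1-enyl]octanoate (CNP0306311.1)
Conditions: CF3CO2H, CH2Cl2, 0 °C
Reagents that add atoms: none
Why: Acidolysis of the ether at its electron-rich benzylic carbon (SN1/E1) releases the hydroxyl with the C4–O bond intact, so C4 keeps its configuration; ionisation at C4 itself is disfavoured by the adjacent enone, and the acidic medium spares the base-sensitive bromo ketone.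

## Compound list

1 | (R)-1-(2,4,6-triisopropylphenyl)ethanol | C[C@@H](O)c1c(C(C)C)cc(C(C)C)cc1C(C)C | starting material
2 | trichloroethylene | ClC=C(Cl)Cl | starting material
3 | dichloroacetylene | ClC#CCl | intermediate
4 | (R)-1-(2,4,6-triisopropylphenyl)ethyl (E)-1,2-dichlorovinyl ether | Cl/C=C(/Cl)O[C@H](C)c1c(C(C)C)cc(C(C)C)cc1C(C)C | intermediate
5 | 8-bromooctanoic acid | OC(=O)CCCCCCCBr | starting material
6 | lithium 2-[(1R)-1-(2,4,6-triisopropylphenyl)ethoxy]ethynide | [Li]C#CO[C@H](C)c1c(C(C)C)cc(C(C)C)cc1C(C)C | intermediate
7 | lithium 8-bromooctanoate | [Li+].[O-]C(=O)CCCCCCCBr | intermediate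
8 | lithium 10-[(1R)-1-(2,4,6-triisopropylphenyl)ethoxy]dec-9-ynoate | [Li+].[O-]C(=O)CCCCCCCC#CO[C@H](C)c1c(C(C)C)cc(C(C)C)cc1C(C)C | intermediate
9 | methyl 10-[(1R)-1-(2,4,6-triisopropylphenyl)ethoxy]dec-9-ynoate | COC(=O)CCCCCCCC#CO[C@H](C)c1c(C(C)C)cc(C(C)C)cc1C(C)C | intermediate
10 | methyl (9Z)-10-[(1R)-1-(2,4,6-triisopropylphenyl)ethoxy]dec-9-enoate | COC(=O)CCCCCCC/C=C\O[C@H](C)c1c(C(C)C)cc(C(C)C)cc1C(C)C | intermediate
11 | tribromoacetyl bromide | BrC(Br)(Br)C(Br)=O | starting material
12 | dibromoketene | BrC(Br)=C=O | intermediate
13 | methyl 8-[(1S,2R)-3,3-dibromo-4-oxo-2-[(1R)-1-(2,4,6-triisopropylphenyl)ethoxy]cyclobutyl]octanoate (chain and alkoxy group cis) | O=C1C(Br)(Br)[C@H](O[C@H](C)c2c(C(C)C)cc(C(C)C)cc2C(C)C)[C@@H]1CCCCCCCC(=O)OC | intermediate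
14 | (Z)-hex-3-en-1-ol | CC/C=C\CCO | starting material
15 | tert-butyl N-[(Z)-hex-3-enyl]-N-(4-methylphenyl)sulfonylcarbamate | CC/C=C\CCN(C(=O)OC(C)(C)C)S(=O)(=O)c1ccc(C)cc1 | intermediate
16 | N-[(Z)-hex-3-enyl]-4-methylbenzenesulfonamide | CC/C=C\CCNS(=O)(=O)c1ccc(C)cc1 | intermediate
17 | N-[(Z)-hex-3-enyl]-4-methyl-N-nitrosobenzenesulfonamide | CC/C=C\CCN(N=O)S(=O)(=O)c1ccc(C)cc1 | intermediate
18 | (Z)-1-diazohex-3-ene | CC/C=C\CC=[N+]=[N-] | intermediate
19 | methyl 8-[(1R,2R,5R)-3,3-dibromo-4-oxo-5-[(Z)-pent-2-enyl]-2-[(1R)-1-(2,4,6-triisopropylphenyl)ethoxy]cyclopentyl]octanoate | CC/C=C\C[C@@H]1[C@@H](CCCCCCCC(=O)OC)[C@@H](O[C@H](C)c2c(C(C)C)cc(C(C)C)cc2C(C)C)C(Br)(Br)C1=O | intermediate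
20 | methyl 8-[(1R,5R)-4,4-dibromo-2-[(Z)-pent-2-enyl]-5-[(1R)-1-(2,4,6-triisopropylphenyl)ethoxy]-3-(trimethylsilyloxy)cyclopent-2-enyl]octanoate | CC/C=C\CC1=C(O[Si](C)(C)C)C(Br)(Br)[C@H](O[C@H](C)c2c(C(C)C)cc(C(C)C)cc2C(C)C)[C@@H]1CCCCCCCC(=O)OC | intermediate
21 | methyl 8-[(1S,2R,5R)-3,3-dibromo-4-oxo-5-[(Z)-pent-2-enyl]-5-(phenylselanyl)-2-[(1R)-1-(2,4,6-triisopropylphenyl)ethoxy]cyclopentyl]octanoate (selenium trans to the C3 chain) | CC/C=C\C[C@@]1([Se]c2ccccc2)[C@@H](CCCCCCCC(=O)OC)[C@@H](O[C@H](C)c2c(C(C)C)cc(C(C)C)cc2C(C)C)C(Br)(Br)C1=O | intermediate
22 | selenoxide of 21 (mixture at selenium) | CC/C=C\C[C@@]1([Se](=O)c2ccccc2)[C@@H](CCCCCCCC(=O)OC)[C@@H](O[C@H](C)c2c(C(C)C)cc(C(C)C)cc2C(C)C)C(Br)(Br)C1=O | intermediate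
23 | methyl 8-[(5R)-4,4-dibromo-3-oxo-2-[(Z)-pent-2-enyl]-5-[(1R)-1-(2,4,6-triisopropylphenyl)ethoxy]cyclopent-1-enyl]octanoate | CC/C=C\CC1=C(CCCCCCCC(=O)OC)[C@@H](O[C@H](C)c2c(C(C)C)cc(C(C)C)cc2C(C)C)C(Br)(Br)C1=O | intermediate
24 | methyl 8-[(4R,5R)-4-bromo-3-oxo-2-[(Z)-pent-2-enyl]-5-[(1R)-1-(2,4,6-triisopropylphenyl)ethoxy]cyclopent-1-enyl]octanoate (bromine cis to the ether) | CC/C=C\CC1=C(CCCCCCCC(=O)OC)[C@@H](O[C@H](C)c2c(C(C)C)cc(C(C)C)cc2C(C)C)[C@@H](Br)C1=O | intermediate
25 | methyl 8-[(4S,5R)-4-bromo-3-oxo-2-[(Z)-pent-2-enyl]-5-[(1R)-1-(2,4,6-triisopropylphenyl)ethoxy]cyclopent-1-enyl]octanoate (bromine trans to the ether) | CC/C=C\CC1=C(CCCCCCCC(=O)OC)[C@@H](O[C@H](C)c2c(C(C)C)cc(C(C)C)cc2C(C)C)[C@H](Br)C1=O | intermediate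
26 | methyl 8-[(4S,5R)-4-bromo-5-hydroxy-3-oxo-2-[(Z)-pent-2-enyl]cyclopent-1-enyl]octanoate | CC/C=C\CC1=C(CCCCCCCC(=O)OC)[C@@H](O)[C@H](Br)C1=O | target

## Step count and risk

Total step count: 13. Longest linear sequence: 10 steps (steps 1, 2, 3, 4, 8, 9, 10, 11, 12, 13, from 1); the diazo branch adds steps 5 to 7 before the convergence in step 8.

Steps least certain to work:

Step 8 (key step). Most likely failure is slow addition of the hindered secondary diazoalkane to the crowded carbonyl, so that decay of 18 (cycloaddition onto its own alkene, azine formation), epoxide formation or a second homologation competes. Fallback: the bond formation is divided. From 13, diazomethane (the best-established partner for α,α-dihalocyclobutanones, made and used in ether in dedicated smooth glassware) inserts CH2 with the same C3 migration to give methyl 8-[(1R,2R)-3,3-dibromo-4-oxo-2-[(1R)-1-(2,4,6-triisopropylphenyl)ethoxy]cyclopentyl]octanoate F1. Its only enolisable position is C2; the lithium enolate (LiN(SiMe3)2, THF, −78 °C) is alkylated with (Z)-1-bromopent-2-ene, trans to the C3 chain, which returns to the route at 19.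

Step 10. Most likely failure is syn-elimination toward the side-chain methylene instead of the ring hydrogen, because those hydrogens are allylic and the exocyclic product is a conjugated dienone. Fallback: a palladium dehydrosilylation (Saegusa–Ito oxidation) in place of the chalcogen elimination. From 20, stoichiometric Pd(OAc)2 in MeCN at rt gives a divalent palladium enolate whose β-hydride elimination is reversible and, for 2-alkylcycloalkenyl silyl ethers, usually ends at the endocyclic enone; the deposited metal is filtered off at once to limit contact of zerovalent palladium with the C–Br bonds. The route is rejoined at 23 and no new compound is involved.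

Step 4. Most likely failure is loss of material through oligomerisation of the short-lived dibromoketene and cleavage of the enol ether by the zinc bromide formed, with a lower facial preference than the smaller dichloroketene would show. Fallback: the chlorine series with late halogen exchange. From 10, dichloroketene F2 (Zn–Cu couple, trichloroacetyl chloride, Et2O) gives methyl 8-[(1S,2R)-3,3-dichloro-4-oxo-2-[(1R)-1-(2,4,6-triisopropylphenyl)ethoxy]cyclobutyl]octanoate F3. Ring enlargement with 18 as in step 8 gives the dichlorocyclopentanone F4. The operations of steps 9 and 10 lead through the silyl enol ether F5, the selenide F6 and the selenoxide F7 to the dichloro enone F8. Silane reduction as in step 11 gives the cis chloro ketone F9. LiBr in acetone then displaces chloride with inversion and gives the trans bromide directly, which rejoins the route at 25.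

Step 11. Most likely failures are over-reduction to the halogen-free ketone and Z to E isomerisation of the side-chain alkene by reversible addition of the silyl radical. Fallback: a two-electron reduction in a protic medium. From 23, Zn–Cu couple in NH4Cl-saturated MeOH at −20 °C reduces the far more reactive gem-dibromide, and the zinc enolate is protonated by the medium before it can expel the C4 ether; this gives 24 without radical intermediates and involves no new compound.

Step 12. Most likely failure is incomplete inversion because backside attack at C5 is slowed by the neighbouring auxiliary ether, or erosion of material if adventitious base starts enolisation toward C5. Fallback: the order of the last two operations is reversed. From 24, CF3CO2H in CH2Cl2 removes the auxiliary first to give the cis bromo alcohol methyl 8-[(4R,5R)-4-bromo-5-hydroxy-3-oxo-2-[(Z)-pent-2-enyl]cyclopent-1-enyl]octanoate F10. Bromide exchange (Bu4NBr, MeCN, rt) on this much less hindered substrate then equilibrates C5 to the trans arrangement, which rejoins the route at 26.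

## Further compounds

F1 | step 8 | methyl 8-[(1R,2R)-3,3-dibromo-4-oxo-2-[(1R)-1-(2,4,6-triisopropylphenyl)ethoxy]cyclopentyl]octanoate | O=C1C[C@@H](CCCCCCCC(=O)OC)[C@@H](O[C@H](C)c2c(C(C)C)cc(C(C)C)cc2C(C)C)C1(Br)Br
F0 | step 10 | none | none
F2 | step 4 | dichloroketene | ClC(Cl)=C=O
F3 | step 4 | methyl 8-[(1S,2R)-3,3-dichloro-4-oxo-2-[(1R)-1-(2,4,6-triisopropylphenyl)ethoxy]cyclobutyl]octanoate | O=C1C(Cl)(Cl)[C@H](O[C@H](C)c2c(C(C)C)cc(C(C)C)cc2C(C)C)[C@@H]1CCCCCCCC(=O)OC
F4 | step 4 | methyl 8-[(1R,2R,5R)-3,3-dichloro-4-oxo-5-[(Z)-pent-2-enyl]-2-[(1R)-1-(2,4,6-triisopropylphenyl)ethoxy]cyclopentyl]octanoate | CC/C=C\C[C@@H]1[C@@H](CCCCCCCC(=O)OC)[C@@H](O[C@H](C)c2c(C(C)C)cc(C(C)C)cc2C(C)C)C(Cl)(Cl)C1=O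
F5 | step 4 | methyl 8-[(1R,5R)-4,4-dichloro-2-[(Z)-pent-2-enyl]-5-[(1R)-1-(2,4,6-triisopropylphenyl)ethoxy]-3-(trimethylsilyloxy)cyclopent-2-enyl]octanoate | CC/C=C\CC1=C(O[Si](C)(C)C)C(Cl)(Cl)[C@H](O[C@H](C)c2c(C(C)C)cc(C(C)C)cc2C(C)C)[C@@H]1CCCCCCCC(=O)OC
F6 | step 4 | methyl 8-[(1S,2R,5R)-3,3-dichloro-4-oxo-5-[(Z)-pent-2-enyl]-5-(phenylselanyl)-2-[(1R)-1-(2,4,6-triisopropylphenyl)ethoxy]cyclopentyl]octanoate | CC/C=C\C[C@@]1([Se]c2ccccc2)[C@@H](CCCCCCCC(=O)OC)[C@@H](O[C@H](C)c2c(C(C)C)cc(C(C)C)cc2C(C)C)C(Cl)(Cl)C1=O
F7 | step 4 | selenoxide of F6 (mixture at selenium) | CC/C=C\C[C@@]1([Se](=O)c2ccccc2)[C@@H](CCCCCCCC(=O)OC)[C@@H](O[C@H](C)c2c(C(C)C)cc(C(C)C)cc2C(C)C)C(Cl)(Cl)C1=O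
F8 | step 4 | methyl 8-[(5R)-4,4-dichloro-3-oxo-2-[(Z)-pent-2-enyl]-5-[(1R)-1-(2,4,6-triisopropylphenyl)ethoxy]cyclopent-1-enyl]octanoate | CC/C=C\CC1=C(CCCCCCCC(=O)OC)[C@@H](O[C@H](C)c2c(C(C)C)cc(C(C)C)cc2C(C)C)C(Cl)(Cl)C1=O
F9 | step 4 | methyl 8-[(4R,5R)-4-chloro-3-oxo-2-[(Z)-pent-2-enyl]-5-[(1R)-1-(2,4,6-triisopropylphenyl)ethoxy]cyclopent-1-enyl]octanoate | CC/C=C\CC1=C(CCCCCCCC(=O)OC)[C@@H](O[C@H](C)c2c(C(C)C)cc(C(C)C)cc2C(C)C)[C@@H](Cl)C1=O
F0 | step 11 | none | none
F10 | step 12 | methyl 8-[(4R,5R)-4-bromo-5-hydroxy-3-oxo-2-[(Z)-pent-2-enyl]cyclopent-1-enyl]octanoate | CC/C=C\CC1=C(CCCCCCCC(=O)OC)[C@@H](O)[C@@H](Br)C1=O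
A1 | alternative 1 | methyl 8-[(5S)-5-hydroxy-3-oxo-2-[(Z)-pent-2-enyl]cyclopent-1-enyl]octanoate | CC/C=C\CC1=C(CCCCCCCC(=O)OC)[C@@H](O)CC1=O
A2 | alternative 1 | methyl 8-[5-(hydroxymethyl)-4-[(Z)-pent-2-enyl]furan-3-yl]octanoate | OCc1occ(CCCCCCCC(=O)OC)c1C/C=C\CC
A3 | alternative 2 | methyl 8-[(3S,5S)-5-(tert-butyldimethylsilyloxy)-3-hydroxy-2-[(Z)-pent-2-enyl]cyclopent-1-enyl]octanoate | CC/C=C\CC1=C(CCCCCCCC(=O)OC)[C@@H](O[Si](C)(C)C(C)(C)C)C[C@@H]1O
A4 | alternative 2 | methyl (9Z,12Z)-9-[(1S)-1-(tert-butyldimethylsilyloxy)-3-oxopropyl]-10-iodopentadeca-9,12-dienoate | CC/C=C\C/C(I)=C(/[C@@H](O[Si](C)(C)C(C)(C)C)CC=O)CCCCCCCC(=O)OC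
A5 | alternative 3 | methyl 8-[(5S)-5-(tert-butyldimethylsilyloxy)-3-oxo-2-[(Z)-pent-2-enyl]cyclopent-1-enyl]octanoate | CC/C=C\CC1=C(CCCCCCCC(=O)OC)[C@@H](O[Si](C)(C)C(C)(C)C)CC1=O
A6 | alternative 3 | methyl (9Z,12Z)-9-[1-(tert-butyldimethylsilyloxy)ethenyl]-10-formylpentadeca-9,12-dienoate | CC/C=C\C/C(C=O)=C(/C(=C)O[Si](C)(C)C(C)(C)C)CCCCCCCC(=O)OC
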